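The same charge goes into each vessel below, and Sunday's tank holds it on average ten times as long as Saturday's, 40.0 h against 4.0 h.

    starting material + free catalyst ⇌ catalyst intermediate A (K1 = 0.66 M⁻¹, k1 = 46 M⁻¹ h⁻¹)
    catalyst intermediate A → free catalyst + target (k2 = 160 h⁻¹)
    second substrate + free catalyst ⇌ catalyst intermediate B (K3 = 1.4 M⁻¹, k3 = 24 M⁻¹ h⁻¹)
    catalyst intermediate B → free catalyst + second product (k4 = 83 h⁻¹)
    free catalyst + added ligand ⇌ idle complex, settled at all times (K5 = 2.9 M⁻¹)

| flask | starting material | second substrate | free catalyst | added ligand | remark | time |
|---|---|---|---|---|---|---|
| Sunday's | 2.0 M | 2.00 M | 22 mM | 110 mM | one stirred flow tank at steady state, fed with the mixture as stated, mean residence time 40.0 h |  |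
| Wednesday's | 2.0 M | 2.00 M | 22 mM | 110 mM | a closed flask charged with all of it at once and left for 4.0 h | 4.0 h |
| Friday's | 2.0 M | 2.00 M (fed, over 3.20 h) | 22 mM | 110 mM | all but second substrate at the start; second substrate goes in evenly over 3.20 h, the run ends at 4.0 h | 4.0 h |
| Saturday's | 2.0 M | 2.00 M | 22 mM | 110 mM | a single well-mixed tank run continuously and read at steady state, 4.0 h in it on average |  |

- the stated concentrations are those of everything mixed, before any reaction; amounts are the same in each set-up
- the feed brings no volume worth counting
- run time (Wednesday's): 4.0 h

1. the set-up with the highest amount of target at the outlet or at the end, in percent of the starting material put in ("none" if the first two lie within 2 percentage points) (Sunday's / Wednesday's / Friday's / Saturday's / none)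
2. amount of target at the outlet or at the end, in percent of the starting material put in, Sunday's
3. amount of target at the outlet or at the end, in percent of the starting material put in, Wednesday's
4. amount of target at the outlet or at the end, in percent of the starting material put in, Friday's
5. amount of target at the outlet or at the end, in percent of the starting material put in, Saturday's

Must the catalyst intermediates be followed through time? No. On Wednesday's charge, catalyst intermediate A has a half-life of 0.26 min by its step to target alone, while starting material has 0.68 h by its forward binding alone, so I hold the intermediate steady at whatever its formation demands.

What, then, is the constant for making target? Binding times the share of intermediate A that goes forward rather than back gives 32.0 M⁻¹ h⁻¹, which multiplies starting material and free catalyst.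

And how much free catalyst is there? That is the weak spot: its amount changes as the substrates run down. For each free catalyst, the charge at the start holds 0.32 of idle complex, 0.401 of intermediate A and 0.479 of intermediate B. Free catalyst therefore starts at 10.0 mM. With both substrates reckoned as zero, it is 16.7 mM.

How do you join those ends? The reciprocal of free catalyst runs in a straight line with the substrates, so I take the midway load, which gives 12.5 mM. The product 0.401 h⁻¹ is the clearing rate: the pseudo-first-order constant at which starting material becomes target, with the substrates at midway load.

What does it give? Wednesday's closed flask gives 79.9 % by the exponential. Saturday's tank works at its outlet concentration, so stay times rate over one plus that gives 61.6 %.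

Friday's? Friday's flask starts with no second substrate, so its free catalyst opens at 12.8 mM, more than the 10.0 mM of Wednesday's flask, and I put its target above my estimate for Wednesday's, at more than 79.9 %.

Is midway load fair for Sunday's tank? No. Its stay is 16.0 clearing times, so little substrate stands in it, and I use the empty-end catalyst instead, which gives 95.5 %. The best is then Sunday's.

The forecast named Sunday's, with 95.4 %, 78.6 %, 80.7 % and 62.4 % in the order asked, and said: “The ten-fold longer residence time therefore wins outright for Sunday's tank”.

The simulation gives Sunday's as best, with 95.4 % for Sunday's, 78.7 % for Wednesday's, 80.7 % for Friday's and 62.4 % for Saturday's.

Against the clearing time of 2.50 h, Saturday's average stay of 4.0 h is 1.60 clearing times, which puts starting material in Saturday's tank at 0.768 M beside the reading of 0.750 M. Sunday's average stay of 40.0 h is 16.0 clearing times, and in Sunday's tank 4.60 % of the starting material put in has not become target.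

The numbers of this flask were drawn at random within sensible limits; the result is computed.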